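**Retrosynthetic overview**
1. Hidden symmetry: rings A and B are the same building block, 3,4,5-trimethoxyphenol functionalised at C2. The C2–C3–C4 bridge is split into an ethyne unit and CO.
2. Last move: one-pot BCl3 unmasking of a 6'-O-benzyl-5-O-methyl flavone (benzyl ether cleavage plus carbonyl-chelated 5-O-demethylation).
3. Key step, used in place of Baker–Venkataraman or chalcone chemistry: Pd-catalysed three-component carbonylative annulation of 2-iodo-3,4,5-trimethoxyphenol, CO and an ortho-benzyloxy aryl alkyne. It makes C4a–C4, C4–C3 and O1–C2 in one operation.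
4. The alkyne comes from the same iodophenol by O-benzylation and Sonogashira ethynylation. The iodophenol comes from the symmetric phenol, which has only one kind of free ring position.
5. Ring order: A and B are bought intact. The pyranone ring C is the only ring formed, in the key step.

Assumption: the target has no stereocentre and no stereogenic double bond, and its C2–C1' axis rotates freely at room temperature, so it is achiral and needs no stereocontrol.
Assumption: small feedstock reagents (NIS, BnBr, TMS-acetylene, CO) are not numbered; each is given with its SMILES in the step where it adds atoms.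

**Step 1**
Reactants: 1 3,4,5-trimethoxyphenol
Product: 2 2-iodo-3,4,5-trimethoxyphenol
Conditions: NIS (1.0 equiv, slow addition), MeCN, −20 → 0 °C, dark
Reagents that add atoms: N-iodosuccinimide, O=C1CCC(=O)N1I
Why: Electrophilic aromatic iodination (SEAr); the two free positions are equivalent by symmetry and strongly activated (ortho to OH, ortho and para to OMe), so one equivalent of NIS at low temperature gives a single mono-iodide, and no stereocentre is formed.

**Step 2**
Reactants: 2 2-iodo-3,4,5-trimethoxyphenol (about half of the material; the rest is kept for step 4)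
Product: 3 1-(benzyloxy)-2-iodo-3,4,5-trimethoxybenzene
Conditions: BnBr, K2CO3, DMF, rt
Reagents that add atoms: benzyl bromide, BrCc1ccccc1
Why: Williamson ether synthesis; the phenoxide is benzylated by SN2, the aryl iodide is untouched, and masking the OH prevents benzofuran formation once the ortho alkyne is in place.

**Step 3**
Reactants: 3 1-(benzyloxy)-2-iodo-3,4,5-trimethoxybenzene
Product: 5 1-(benzyloxy)-2-ethynyl-3,4,5-trimethoxybenzene, via TMS-alkyne 4 (not isolated)
Conditions: TMS-acetylene, PdCl2(PPh3)2 (5 mol %), CuI (10 mol %), Et3N/THF, 65 °C; then K2CO3 (20 mol %), MeOH, rt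
Reagents that add atoms: ethynyltrimethylsilane, C#C[Si](C)(C)C
Why: Sonogashira coupling, which works on doubly ortho-alkoxylated aryl iodides with gentle heating, followed by methoxide-catalysed protodesilylation of the C(sp)–Si bond; ethers are inert to both stages.

**Step 4**
Reactants: 2 2-iodo-3,4,5-trimethoxyphenol; 5 1-(benzyloxy)-2-ethynyl-3,4,5-trimethoxybenzene
Product: 8 6'-benzyloxy-5,6,7,2',3',4'-hexamethoxyflavone, via ynone 6 (not isolated), via enaminone 7 (not isolated)
Conditions: CO (20 bar), PdCl2(dppf) (5 mol %), Et2NH, 120 °C, autoclave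
Reagents that add atoms: carbon monoxide, [C-]#[O+]
Why: Pd-catalysed carbonylative Sonogashira annulation (Torii–Kalinin flavone synthesis): oxidative addition into the C–I bond of 2, CO insertion (favoured over direct alkynylation because the aryl–Pd carbon is flanked by two ortho oxygens) and coupling with 5 give ynone 6, Et2NH adds in aza-Michael fashion to give enaminone 7, and the ortho phenol displaces the amine in a 6-endo addition–elimination that gives the flavone rather than the aurone; ring C is closed and no stereocentre is created.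

**Step 5**
Reactants: 8 6'-benzyloxy-5,6,7,2',3',4'-hexamethoxyflavone
Product: 10 5,6'-dihydroxy-6,7,2',3',4'-pentamethoxyflavone (target), via debenzylated flavone 9 (not isolated)
Conditions: BCl3 (5 equiv), pentamethylbenzene (5 equiv), CH2Cl2, −78 → 0 °C; then H2O
Reagents that add atoms: none
Why: Lewis-acid ether cleavage: BCl3 ionises the benzyl ether at −78 °C and pentamethylbenzene traps the benzyl cation by Friedel–Crafts alkylation (so the electron-rich flavone rings are not C-benzylated), giving 9 as its boron aryloxide, and on warming the boron chelated between C4=O and the peri 5-oxygen delivers chloride to the 5-O-methyl group only, because the other five methoxy groups cannot form that six-membered chelate; no stereocentre is involved.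

**Compound list**
1 | 3,4,5-trimethoxyphenol | COc1cc(O)cc(OC)c1OC | starting material
2 | 2-iodo-3,4,5-trimethoxyphenol | COc1cc(O)c(I)c(OC)c1OC | intermediate
3 | 1-(benzyloxy)-2-iodo-3,4,5-trimethoxybenzene | COc1cc(OCc2ccccc2)c(I)c(OC)c1OC | intermediate
4 | {[2-(benzyloxy)-4,5,6-trimethoxyphenyl]ethynyl}trimethylsilane (formed in situ) | COc1cc(OCc2ccccc2)c(C#C[Si](C)(C)C)c(OC)c1OC | intermediate
5 | 1-(benzyloxy)-2-ethynyl-3,4,5-trimethoxybenzene | COc1cc(OCc2ccccc2)c(C#C)c(OC)c1OC | intermediate
6 | 3-[2-(benzyloxy)-4,5,6-trimethoxyphenyl]-1-(2-hydroxy-4,5,6-trimethoxyphenyl)prop-2-yn-1-one (formed in situ) | COc1cc(OCc2ccccc2)c(C#CC(=O)c2c(O)cc(OC)c(OC)c2OC)c(OC)c1OC | intermediate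
7 | (E)-3-[2-(benzyloxy)-4,5,6-trimethoxyphenyl]-3-(diethylamino)-1-(2-hydroxy-4,5,6-trimethoxyphenyl)prop-2-en-1-one (formed in situ) | CCN(CC)/C(=C/C(=O)c1c(O)cc(OC)c(OC)c1OC)c1c(OCc2ccccc2)cc(OC)c(OC)c1OC | intermediate
8 | 6'-benzyloxy-5,6,7,2',3',4'-hexamethoxyflavone, i.e. 2-[2-(benzyloxy)-4,5,6-trimethoxyphenyl]-5,6,7-trimethoxy-4H-chromen-4-one | COc1cc(OCc2ccccc2)c(-c2cc(=O)c3c(OC)c(OC)c(OC)cc3o2)c(OC)c1OC | intermediate
9 | 6'-hydroxy-5,6,7,2',3',4'-hexamethoxyflavone (formed in situ, held as its boron aryloxide until work-up) | COc1cc(O)c(-c2cc(=O)c3c(OC)c(OC)c(OC)cc3o2)c(OC)c1OC | intermediate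
10 | 5,6'-dihydroxy-6,7,2',3',4'-pentamethoxyflavone (achiral) | COc1cc(O)c(-c2cc(=O)c3c(O)c(OC)c(OC)cc3o2)c(OC)c1OC | target

**Totals**
Total step count: 5.
Longest linear sequence: 5 steps (1 → 2 → 3 → 5 → 8 → 10). Compound 2 enters twice, in steps 2 and 4.

**Three steps most likely to fail**

Step 4, the key carbonylative annulation, carries the highest risk.
- Both partners are electron-rich and doubly ortho-substituted.
- Oxidative addition under CO may be slow.
- Hydrodeiodination, CO-free coupling to a 2-arylbenzofuran, or aminocarbonylation to the diethylamide may compete.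

The fallback builds ynone 6 by polar acetylide chemistry without Pd or CO. It sets out from 1 and 5 and comes back to the route at 6 (and through it at 8). Phenol 1 is protected (MOMCl, iPr2NEt, CH2Cl2) as 1,2,3-trimethoxy-5-(methoxymethoxy)benzene F1. F1 is lithiated between OMOM and OMe by cooperative directed ortho-metalation (n-BuLi, THF, 0 °C) and quenched with DMF to give 2,3,4-trimethoxy-6-(methoxymethoxy)benzaldehyde F2. The lithium acetylide of 5 (n-BuLi, THF, −78 °C) adds to F2 to give racemic 3-[2-(benzyloxy)-4,5,6-trimethoxyphenyl]-1-[2,3,4-trimethoxy-6-(methoxymethoxy)phenyl]prop-2-yn-1-ol F3, whose stereocentre is erased in the next operation. MnO2 in CH2Cl2 oxidises it to 3-[2-(benzyloxy)-4,5,6-trimethoxyphenyl]-1-[2,3,4-trimethoxy-6-(methoxymethoxy)phenyl]prop-2-yn-1-one F4. HCl in MeOH removes the MOM group to release 6, which is closed through 7 to 8 with Et2NH in EtOH.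

Step 5, the one-pot double dealkylation, may over-demethylate at 6-OMe once the 5-O-boron chelate has formed, and some C-benzylation could occur. The fallback decouples the two events and makes the first one reductive. It sets out from 8 and comes back at 10. Hydrogenolysis (H2, 1 atm, Pd/C, EtOAc/MeOH) removes the benzyl group and 9 is isolated. Then 9 is treated with AlCl3 in MeCN (60 °C, then dilute HCl), where an aluminium chelate between C4=O and O5 cleaves only the 5-O-methyl group. No compound outside the list is made.

Step 3, the Sonogashira coupling, uses a hindered, electron-rich iodide. Conversion may be sluggish and Glaser dimerisation of the alkyne may consume the reagent. The fallback replaces cross-coupling by one-carbon homologation of an aldehyde. It sets out from 3 and comes back at 5. I/Mg exchange (iPrMgCl·LiCl, THF, 0 °C) and a DMF quench give 2-(benzyloxy)-4,5,6-trimethoxybenzaldehyde F5. The Ohira–Bestmann reagent (dimethyl (1-diazo-2-oxopropyl)phosphonate, K2CO3, MeOH, rt) then converts F5 into alkyne 5.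

**Further compounds**
F1 | step 4 | 1,2,3-trimethoxy-5-(methoxymethoxy)benzene | COCOc1cc(OC)c(OC)c(OC)c1
F2 | step 4 | 2,3,4-trimethoxy-6-(methoxymethoxy)benzaldehyde | COCOc1cc(OC)c(OC)c(OC)c1C=O
F3 | step 4 | 3-[2-(benzyloxy)-4,5,6-trimethoxyphenyl]-1-[2,3,4-trimethoxy-6-(methoxymethoxy)phenyl]prop-2-yn-1-ol (racemic) | COCOc1cc(OC)c(OC)c(OC)c1C(O)C#Cc1c(OCc2ccccc2)cc(OC)c(OC)c1OC
F4 | step 4 | 3-[2-(benzyloxy)-4,5,6-trimethoxyphenyl]-1-[2,3,4-trimethoxy-6-(methoxymethoxy)phenyl]prop-2-yn-1-one | COCOc1cc(OC)c(OC)c(OC)c1C(=O)C#Cc1c(OCc2ccccc2)cc(OC)c(OC)c1OC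
F0 | step 5 | none | none
F5 | step 3 | 2-(benzyloxy)-4,5,6-trimethoxybenzaldehyde | COc1cc(OCc2ccccc2)c(C=O)c(OC)c1OC
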